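## Retrosynthetic overview

1. Target ⇒ 8β-acetoxy-9α-hydroxy-7-oxo furanolabdane. Break the C13–O bond. The spiro-tetrahydrofuran ring is closed last, by adding the 9α-OH and one H across C13=C16 of the furan, which thereby becomes the dihydrofuran.
2. Ring B triad (7-oxo, 8β-OAc, 9α-OH) ⇒ 7β-acetoxy-8(9)-ene. The α-epoxide is opened at C8 by its own acetate (C–O bond formed with inversion), then C7 is oxidised.
3. Furanolabdane ⇒ C12 tosylate + 3-bromofuran (C12–C13 bond, copper-catalysed Grignard coupling).
4. Tosylate ⇒ (+)-sclareolide. Rings A and B, with C5 and C10, come from the chiral pool and the furan is bought, so the spiro ether ring is the only ring made.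

Assumption: labdane numbering and α/β descriptors are used (the SMILES decodes as 5α-H, 10β-Me, 8β-OAc, 9α-O, 13R, the same series as (+)-sclareolide). Operations run in one flask without isolation count as one step.

## Route

Step 1
Reactants: 1 (+)-sclareolide
Product: 2 methyl 13,14,15,16-tetranorlabd-8-en-12-oate
Conditions: conc. H2SO4, MeOH, rt → 50 °C, 48 h; minor alkene isomers removed on AgNO3-silica
Reagents that add atoms: methanol, CO
Why: Acid-catalysed lactone methanolysis followed by E1 dehydration of the tertiary C8 alcohol under equilibrating conditions funnels the alkene isomers to the thermodynamic tetrasubstituted 8(9)-ene, leaving C5 and C10 untouched and erasing C8/C9 on purpose.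

Step 2
Reactants: 2 methyl 13,14,15,16-tetranorlabd-8-en-12-oate
Product: 3 methyl 7-oxo-13,14,15,16-tetranorlabd-8-en-12-oate
Conditions: CrO3, 3,5-dimethylpyrazole, CH2Cl2, −20 °C
Reagents that add atoms: chromium trioxide, O=[Cr](=O)=O
Why: Allylic oxidation with the hexavalent chromium–pyrazole complex takes the only electron-rich ring allylic methylene (C7), because C11–H is deactivated by the ester and C17 is only a methyl group, and no stereocentre is created.

Step 3
Reactants: 3 methyl 7-oxo-13,14,15,16-tetranorlabd-8-en-12-oate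
Product: 4 13,14,15,16-tetranorlabd-8-ene-7β,12-diol
Conditions: LiAlH4 (inverse addition), Et2O, −78 → 0 °C; Rochelle work-up
Reagents that add atoms: none
Why: Hydride reduction adds 1,2 to the enone faster than it enolises it and also reduces the ester, and axial delivery from the α face (away from the 10β-methyl) sets the pseudo-equatorial 7β-OH.

Step 4
Reactants: 4 13,14,15,16-tetranorlabd-8-ene-7β,12-diol
Product: 5 7β-hydroxy-13,14,15,16-tetranorlabd-8-en-12-yl 4-methylbenzenesulfonate
Conditions: TsCl (1.1 equiv), pyridine, 0 °C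
Reagents that add atoms: 4-toluenesulfonyl chloride, Cc1ccc(cc1)S(=O)(=O)Cl
Why: Selective sulfonylation works because the unhindered primary alcohol reacts far faster than the secondary allylic alcohol flanked by the tetrasubstituted alkene, and no stereocentre is touched.

Step 5
Reactants: 5 7β-hydroxy-13,14,15,16-tetranorlabd-8-en-12-yl 4-methylbenzenesulfonate; 6 3-bromofuran
Product: 9 15,16-epoxylabda-8,13(16),14-trien-7β-ol, via 3-furyllithium 7 (not isolated), via 3-furylmagnesium bromide 8 (not isolated)
Conditions: 6 (3.5 equiv), n-BuLi, THF, −78 °C; MgBr2·OEt2, −78 → 0 °C; then 5, Li2CuCl4 (5 mol%), THF, 0 °C → rt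
Reagents that add atoms: 3-bromofuran (6), Brc1ccoc1
Why: In this Kochi–Schlosser copper-catalysed sp3–sp2 coupling, cold transmetalation stops the 3-furyl to 2-furyl isomerisation, one equivalent of 8 merely deprotonates the 7-OH, and the unhindered C12 is substituted without touching a stereocentre.

Step 6
Reactants: 9 15,16-epoxylabda-8,13(16),14-trien-7β-ol
Product: 10 15,16-epoxylabda-8,13(16),14-trien-7β-yl acetate
Conditions: Ac2O, pyridine, DMAP (cat.), CH2Cl2, rt
Reagents that add atoms: acetic anhydride, CC(=O)OC(C)=O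
Why: DMAP-catalysed O-acylation proceeds with retention at C7 and installs the acetyl group that ends up on O-8 of the target.

Step 7
Reactants: 10 15,16-epoxylabda-8,13(16),14-trien-7β-yl acetate
Product: 13 8β-acetoxy-15,16-epoxylabda-13(16),14-diene-7β,9α-diol, via 8α,9α-epoxide 11 (not isolated), via 7β,8β-acetoxonium ion 12 (not isolated)
Conditions: mCPBA (1.05 equiv), CH2Cl2, −10 °C; then H2O (5 equiv), camphorsulfonic acid (10 mol%), 0 °C, short contact; NaHCO3 quench
Reagents that add atoms: 3-chloroperbenzoic acid, OOC(=O)c1cccc(Cl)c1; water, O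
Why: Prilezhaev epoxidation takes the tetrasubstituted alkene before the β-substituted furan and from the α face (anti to the 10β-Me and 7β-OAc), the acid then opens the epoxide trans-diaxially (Fürst–Plattner) with anchimeric attack of the 7β-acetate carbonyl on C8 from the β face (inversion at C8, 9α-O retained), and stereoelectronic collapse of the hydrated acetoxonium gives the axial ester and equatorial alcohol, so 8β-OAc and 9α-OH are both set here.

Step 8
Reactants: 13 8β-acetoxy-15,16-epoxylabda-13(16),14-diene-7β,9α-diol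
Product: 14 8β-acetoxy-9α-hydroxy-15,16-epoxylabda-13(16),14-dien-7-one
Conditions: Dess–Martin periodinane, CH2Cl2, 0 °C → rt, run directly on crude 13
Reagents that add atoms: none
Why: Dess–Martin oxidation takes the only secondary alcohol, spares the furan, tertiary alcohol and acetate, and removes the possibility of O8→O7 acyl migration (the 9α-OH is trans-diaxial to the acetate and cannot accept it).

Step 9
Reactants: 14 8β-acetoxy-9α-hydroxy-15,16-epoxylabda-13(16),14-dien-7-one
Product: 16 (13R)-8β-acetoxy-9α,13;15,16-diepoxylabd-14-en-7-one, via 2H-furanium cation 15 (not isolated)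
Conditions: [trans-N,N'-bis(3,5-di-tert-butylsalicylidene)-1,2-cyclohexanediaminato]cobalt, C36H52CoN2O2 (10 mol%, matched enantiomer), 1-fluoro-2,4,6-trimethylpyridinium triflate (1.5 equiv), (Me2SiH)2O (1.5 equiv), Na2HPO4 (3 equiv, powdered), PhCF3, 0 °C, Ar; chromatography on Et3N-washed silica
Reagents that add atoms: none
Why: Proposed new method: a dearomative, contra-thermodynamic intramolecular hydroalkoxylation of a 3-alkylfuran, in which the cobalt hydride formed from the divalent cobalt salen complex, the N–F oxidant and the silane transfers H• to the furan α-carbon C16 (giving the tertiary, allyl- and oxygen-stabilised radical, a step estimated to be within a few kcal/mol as favourable as HAT to a 1,1-disubstituted alkene), the radical is captured and oxidised to a tetravalent alkylcobalt species equivalent to cation 15, and the 9α-OH, which can reach only C13 (5-exo), displaces it while the buffer takes the proton, so that Si–F bond formation pays for the lost aromaticity and no acid is present to reverse the closure; C13 is set as R because the bulkier new C16H2 turns toward the equatorial C17-methyl side and the flat C14–H toward the syn-axial H-1α, a modest substrate bias that the chiral salen ligand is meant to reinforce; the closest known reaction type is the cobalt-salen MHAT/radical-polar crossover hydroalkoxylation of unactivated alkenes, which has not been shown on a furan C=C bond.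

## Compound list

1 | (+)-sclareolide (5α-H, 9α-H, 10β-Me, 8α-O lactone) | C[C@]12CCCC([C@@H]1CC[C@@]3([C@@H]2CC(=O)O3)C)(C)C | starting material
2 | methyl 13,14,15,16-tetranorlabd-8-en-12-oate (5α-H, 10β-Me) | COC(=O)CC1=C(C)CC[C@H]2C(C)(C)CCC[C@]12C | intermediate
3 | methyl 7-oxo-13,14,15,16-tetranorlabd-8-en-12-oate | COC(=O)CC1=C(C)C(=O)C[C@H]2C(C)(C)CCC[C@]12C | intermediate
4 | 13,14,15,16-tetranorlabd-8-ene-7β,12-diol | O[C@H]1C[C@H]2C(C)(C)CCC[C@]2(C)C(CCO)=C1C | intermediate
5 | 7β-hydroxy-13,14,15,16-tetranorlabd-8-en-12-yl 4-methylbenzenesulfonate | O[C@H]1C[C@H]2C(C)(C)CCC[C@]2(C)C(CCOS(=O)(=O)c2ccc(C)cc2)=C1C | intermediate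
6 | 3-bromofuran | Brc1ccoc1 | starting material
7 | 3-furyllithium (not isolated) | [Li]c1ccoc1 | intermediate
8 | 3-furylmagnesium bromide (not isolated) | Br[Mg]c1ccoc1 | intermediate
9 | 15,16-epoxylabda-8,13(16),14-trien-7β-ol | O[C@H]1C[C@H]2C(C)(C)CCC[C@]2(C)C(CCc2ccoc2)=C1C | intermediate
10 | 15,16-epoxylabda-8,13(16),14-trien-7β-yl acetate | CC(=O)O[C@H]1C[C@H]2C(C)(C)CCC[C@]2(C)C(CCc2ccoc2)=C1C | intermediate
11 | 7β-acetoxy-8α,9α;15,16-diepoxylabda-13(16),14-diene (not isolated) | CC(=O)O[C@H]1C[C@H]2C(C)(C)CCC[C@]2(C)[C@]3(CCc4ccoc4)O[C@]13C | intermediate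
12 | 2-methyl-1,3-dioxolan-2-ylium ion bridging O-7β and O-8β, 9α-OH free (not isolated) | CC1=[O+][C@@]2(C)[C@@H](O1)C[C@H]3C(C)(C)CCC[C@]3(C)[C@@]2(O)CCc2ccoc2 | intermediate
13 | 8β-acetoxy-15,16-epoxylabda-13(16),14-diene-7β,9α-diol | CC(=O)O[C@@]1(C)[C@@H](O)C[C@H]2C(C)(C)CCC[C@]2(C)[C@@]1(O)CCc1ccoc1 | intermediate
14 | 8β-acetoxy-9α-hydroxy-15,16-epoxylabda-13(16),14-dien-7-one | CC(=O)O[C@@]1(C)C(=O)C[C@H]2C(C)(C)CCC[C@]2(C)[C@@]1(O)CCc1ccoc1 | intermediate
15 | C16-hydrogenated 2H-furanium cation of 14, or its tetravalent alkylcobalt equivalent (not isolated) | CC(=O)O[C@@]1(C)C(=O)C[C@H]2C(C)(C)CCC[C@]2(C)[C@@]1(O)CCC1=CC=[O+]C1 | intermediate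
16 | (13R)-8β-acetoxy-9α,13;15,16-diepoxylabd-14-en-7-one (5α-H, 10β-Me) | CC(=O)O[C@@]1(C)C(=O)C[C@H]2C(C)(C)CCC[C@]2(C)[C@@]12CC[C@]1(C=COC1)O2 | target

## Step count and risks

Total steps: 9. Longest linear sequence: 9 (from 1; compound 6 enters in step 5).

**Risk 1, step 9 (the new reaction).**
- The cobalt hydride may evolve H2 faster than it reacts with an aromatic C=C bond.
- HAT at C15 would lead to a 9,16-ether.
- Cation 15 may simply lose its proton, which only returns 14 and is not destructive.
- The diastereomer ratio at C13 may be low, so both catalyst enantiomers should be compared.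
- The product enol ether may react further, so the reaction should be stopped at partial conversion and 14 recycled.

The fallback uses known chemistry, sets out from 14 and returns at 16. Photo-oxygenation of the furan with singlet oxygen and i-Pr2NEt (O2, rose bengal, hν, CH2Cl2, −78 °C) gives 8β-acetoxy-9α,16-dihydroxy-7-oxolabd-13-en-15,16-olide F1. NaBH4 (1 equiv, MeOH, −40 °C) reduces only the masked aldehyde, and relactonisation gives 8β-acetoxy-9α-hydroxy-7-oxolabd-13-en-15,16-olide F2. Catalytic DBU (CH2Cl2, 0 °C) closes the spiro ether by reversible oxa-Michael addition of the 9α-OH to C13. After separation of the 13-epimer this gives (13R)-8β-acetoxy-9α,13-epoxy-7-oxolabdan-15,16-olide F3. i-Bu2AlH (2.5 equiv, CH2Cl2, −78 °C) reduces the lactone and the ketone but spares the hindered tertiary acetate, giving (13R)-8β-acetoxy-9α,13;15,16-diepoxylabdane-7,15-diol F4 (epimers at C7 and C15 are of no consequence). MsCl/Et3N (−20 °C) dehydrates the more reactive lactol to (13R)-8β-acetoxy-9α,13;15,16-diepoxylabd-14-en-7-ol F5. Dess–Martin periodinane buffered with pyridine then gives 16.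

**Risk 2, step 7.**
- The furan may compete for the peracid.
- The epoxide may ionise at C9, leading to elimination to the 9(11)-ene or a 10-methyl shift.
- Water may open the epoxide directly.
- The orthoacid may collapse to the 7-acetate, or the acetyl may migrate afterwards.

The fallback sets out from 9 and returns at 14. Here the C8 oxygen is delivered directly on the β face and the acetate is put on last. Hydroxyl-directed epoxidation (VO(acac)2 cat., t-BuOOH, toluene, 0 °C, inert to the furan) gives 8β,9β;15,16-diepoxylabda-13(16),14-dien-7β-ol F6. Trans-diaxial hydrolysis (cat. HClO4, THF–H2O, 0 °C; water attacks C9 from the α face) gives 15,16-epoxylabda-13(16),14-diene-7β,8β,9α-triol F7. Parikh–Doering oxidation (SO3·pyridine, DMSO, Et3N) gives 8β,9α-dihydroxy-15,16-epoxylabda-13(16),14-dien-7-one F8. Ac2O/DMAP/Et3N (40 °C) acetylates the less hindered 8-OH rather than the 9-OH, which sits between two quaternary carbons, and gives 14.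

**Risk 3, step 5.**
- The 3-furyl anion may isomerise to 2-furyl.
- The 1-bromobutane formed in the flask competes for the Grignard reagent.
- The tosylate may react slowly as its magnesium alkoxide.

The fallback sets out from 5 (with 6) and returns at 9. It replaces the nucleophile–electrophile coupling by a cross-electrophile coupling that tolerates the free OH. Finkelstein exchange (NaI, acetone, reflux) gives 12-iodo-13,14,15,16-tetranorlabd-8-en-7β-ol F9. This is joined to 6 under nickel catalysis (NiBr2(MeOCH2CH2OMe) 10 mol%, 4,4'-di-tert-butyl-2,2'-bipyridine, Zn dust, DMA, 40 °C) to give 9.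

## Further compounds

F1 | step 9 | 8β-acetoxy-9α,16-dihydroxy-7-oxolabd-13-en-15,16-olide (C16 epimers) | CC(=O)O[C@@]1(C)C(=O)C[C@H]2C(C)(C)CCC[C@]2(C)[C@@]1(O)CCC1=CC(=O)OC1O
F2 | step 9 | 8β-acetoxy-9α-hydroxy-7-oxolabd-13-en-15,16-olide | CC(=O)O[C@@]1(C)C(=O)C[C@H]2C(C)(C)CCC[C@]2(C)[C@@]1(O)CCC1=CC(=O)OC1
F3 | step 9 | (13R)-8β-acetoxy-9α,13-epoxy-7-oxolabdan-15,16-olide | CC(=O)O[C@@]1(C)C(=O)C[C@H]2C(C)(C)CCC[C@]2(C)[C@@]12CC[C@]1(CC(=O)OC1)O2
F4 | step 9 | (13R)-8β-acetoxy-9α,13;15,16-diepoxylabdane-7,15-diol (C7 and C15 epimers) | CC(=O)O[C@@]1(C)C(O)C[C@H]2C(C)(C)CCC[C@]2(C)[C@@]12CC[C@]1(CC(O)OC1)O2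
F5 | step 9 | (13R)-8β-acetoxy-9α,13;15,16-diepoxylabd-14-en-7-ol (C7 epimers) | CC(=O)O[C@@]1(C)C(O)C[C@H]2C(C)(C)CCC[C@]2(C)[C@@]12CC[C@]1(C=COC1)O2
F6 | step 7 | 8β,9β;15,16-diepoxylabda-13(16),14-dien-7β-ol | O[C@H]1C[C@H]2C(C)(C)CCC[C@]2(C)[C@@]3(CCc4ccoc4)O[C@@]13C
F7 | step 7 | 15,16-epoxylabda-13(16),14-diene-7β,8β,9α-triol | O[C@@]1(C)[C@@H](O)C[C@H]2C(C)(C)CCC[C@]2(C)[C@@]1(O)CCc1ccoc1
F8 | step 7 | 8β,9α-dihydroxy-15,16-epoxylabda-13(16),14-dien-7-one | O[C@@]1(C)C(=O)C[C@H]2C(C)(C)CCC[C@]2(C)[C@@]1(O)CCc1ccoc1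
F9 | step 5 | 12-iodo-13,14,15,16-tetranorlabd-8-en-7β-ol | O[C@H]1C[C@H]2C(C)(C)CCC[C@]2(C)C(CCI)=C1C
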